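**Retrosynthetic overview**

1. The target is a chain of seven benzene rings A–G joined by six diaryl ether oxygens; it is released last by cleaving all seventeen methyl ethers of the rings A–G phenol 41.
2. Rings C–G are added one at a time to the ring B phenol 19. Each ether is made by SNAr of the growing phenoxide on a fluorobenzaldehyde (25 for rings C and E, 29 for rings D, F and G), and the formyl group is then turned into the next phenol by Baeyer–Villiger oxidation.
3. The strategy rests on ring A: its ether carbon C1 lies between the hydroxyls at C2 and C6, with a third hydroxyl at C4. This is the phloroglucinol pattern of a folded 2-aryloxy-3,5-dioxo ester, so the hindered ring A/ring B ether is not made by arylation. Ring A is built by Dieckmann closure (C6 onto C1) of diester 14, which already carries ring B as an aryloxy group.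
4. Diester 14 comes from syringaldehyde (ring B) by benzylation, Baeyer–Villiger oxidation, O-alkylation with dimethyl chloromalonate, half-saponification and acylation of the bis(silyloxy)diene of methyl acetoacetate.
5. Order of rings: B (bought) → A (built, step 8) → C → D → E → F → G.

Key step: step 8

Remark: the aryloxy-bearing carbon of 7, 12, 13 and 14 is a stereocentre; these compounds are racemic, the centre is erased in step 8, and the target has no stereocentre.
Remark: 4-fluoro-2,6-dimethoxybenzaldehyde 29 is taken as a catalogue compound; silyl enol ethers 9, 11 and 13 are used as mixtures of double-bond isomers.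

**Route**

Step 1
Reactants: 1 syringaldehyde
Product: 2 4-(benzyloxy)-3,5-dimethoxybenzaldehyde
Conditions: BnBr, K2CO3, DMF, 60 °C
Reagents that add atoms: benzyl bromide, BrCc1ccccc1
Why: Williamson O-benzylation of the phenoxide; the aldehyde is inert to K2CO3.

Step 2
Reactants: 2 4-(benzyloxy)-3,5-dimethoxybenzaldehyde
Product: 4 4-(benzyloxy)-3,5-dimethoxyphenol, via 4-(benzyloxy)-3,5-dimethoxyphenyl formate 3 (not isolated)
Conditions: mCPBA, CH2Cl2, 0 °C to rt; aq. Na2S2O3 wash; then K2CO3 (cat.), MeOH, rt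
Reagents that add atoms: 3-chloroperoxybenzoic acid (mCPBA), OOC(=O)c1cccc(Cl)c1
Why: Baeyer–Villiger (Dakin-type) oxidation in which the electron-rich aryl group migrates to oxygen, followed by methanolysis of the aryl formate; benzyl and methyl ethers are stable to the peracid.

Step 3
Reactants: 4 4-(benzyloxy)-3,5-dimethoxyphenol; 5 dimethyl chloromalonate
Product: 6 dimethyl 2-[4-(benzyloxy)-3,5-dimethoxyphenoxy]propanedioate
Conditions: K2CO3, acetone, reflux
Reagents that add atoms: none
Why: Williamson-type SN2 displacement of chloride at the malonate sp3 carbon by an unhindered phenoxide; this attaches the future ring A/ring B ether oxygen before ring A exists.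

Step 4
Reactants: 6 dimethyl 2-[4-(benzyloxy)-3,5-dimethoxyphenoxy]propanedioate
Product: 7 2-[4-(benzyloxy)-3,5-dimethoxyphenoxy]-3-methoxy-3-oxopropanoic acid (racemic)
Conditions: KOH (1.0 equiv), MeOH/THF, 0 °C; then cold 1 M HCl
Reagents that add atoms: potassium hydroxide, [K+].[OH-]
Why: selective monosaponification of a malonate with one equivalent of hydroxide, the first carboxylate retarding attack on the second ester; the new stereocentre is racemic and is erased in step 8.

Step 5
Reactants: 8 methyl acetoacetate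
Product: 9 methyl 3-(trimethylsilyloxy)but-2-enoate
Conditions: TMSCl, Et3N, hexane, rt
Reagents that add atoms: chlorotrimethylsilane, C[Si](C)(C)Cl
Why: O-silylation of the enol of a β-keto ester (silyl enol ether formation).

Step 6
Reactants: 9 methyl 3-(trimethylsilyloxy)but-2-enoate
Product: 11 1-methoxy-1,3-bis(trimethylsilyloxy)buta-1,3-diene, via lithium ester dienolate 10 (not isolated)
Conditions: LiN(iPr)2, THF, −78 °C; then TMSCl, −78 to 0 °C
Reagents that add atoms: chlorotrimethylsilane, C[Si](C)(C)Cl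
Why: kinetic γ-deprotonation gives the cross-conjugated ester dienolate, which is O-silylated to the 1,3-bis(silyloxy)diene, a storable equivalent of the acetoacetate dianion.

Step 7
Reactants: 7 2-[4-(benzyloxy)-3,5-dimethoxyphenoxy]-3-methoxy-3-oxopropanoic acid; 11 1-methoxy-1,3-bis(trimethylsilyloxy)buta-1,3-diene
Product: 14 dimethyl 2-[4-(benzyloxy)-3,5-dimethoxyphenoxy]-3,5-dioxoheptanedioate (racemic), via half-ester acid chloride 12 (not isolated), via 5-silyl enol ether adduct 13 (not isolated)
Conditions: (COCl)2, DMF (cat.), CH2Cl2, 0 °C to rt, volatiles removed; then 11, CH2Cl2, −78 to 20 °C; aq. NH4Cl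
Reagents that add atoms: none
Why: the acid chloride acylates the terminal carbon of the bis(silyloxy)diene (vinylogous Mukaiyama-type Claisen acylation, run without base so the acidic C–H next to the aryloxy group is not disturbed), and aqueous work-up cleaves the remaining silyl enol ether to the 3,5-dioxo ester.

Step 8
Reactants: 14 dimethyl 2-[4-(benzyloxy)-3,5-dimethoxyphenoxy]-3,5-dioxoheptanedioate
Product: 15 methyl 3-[4-(benzyloxy)-3,5-dimethoxyphenoxy]-2,4,6-trihydroxybenzoate
Conditions: NaOMe (4 equiv), MeOH, 0 °C to rt then 50 °C, Ar; then 1 M HCl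
Reagents that add atoms: none
Why: Methoxide generates the polyenolate of 14; the C6 carbanion (between the C5 ketone and the C7 ester) adds to the C1 ester carbonyl, methoxide leaves, and the resulting 2-aryloxycyclohexane-1,3,5-trione carboxylate enolises to the phloroglucinol, i.e. an intramolecular Claisen (Dieckmann) condensation followed by aromatisation that forms the C1–C6 bond. The closest known reaction type is the base-induced cyclisation of 3,5-dioxopimelates and of acetonedicarboxylate–malonate adducts to phloroglucinol carboxylates. Ring A closes by an allowed 6-exo-trig attack of the enolate on the ester carbonyl. No stereocentre is created, and the racemic C2 centre of 14 becomes the sp2 ether carbon of ring A. The selectivity required is closure from C6 onto C1 rather than from C2 onto C7 or lactonisation to 2-pyranones: closure from C2 would leave a quaternary carbon that cannot aromatise and is reopened by methoxide through retro-Claisen cleavage, and pyranones are opened by methanolysis, so only the C6-to-C1 product leaves the equilibria, as its phenoxide. Because the ether oxygen was attached in step 3 at an sp3 carbon, the doubly ortho-substituted ether of ring A arises without arylation of a hindered oxygen.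

Step 9
Reactants: 15 methyl 3-[4-(benzyloxy)-3,5-dimethoxyphenoxy]-2,4,6-trihydroxybenzoate
Product: 17 2-[4-(benzyloxy)-3,5-dimethoxyphenoxy]benzene-1,3,5-triol, via 3-[4-(benzyloxy)-3,5-dimethoxyphenoxy]-2,4,6-trihydroxybenzoic acid 16 (not isolated)
Conditions: 2 M aq. NaOH (degassed), 90 °C, Ar; then HCl to pH 1, 60 °C
Reagents that add atoms: none
Why: ester saponification followed by decarboxylation of the 2,4,6-trihydroxybenzoic acid, which loses CO2 readily in warm acid through its β-keto acid tautomer; exclusion of air protects the phloroglucinol.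

Step 10
Reactants: 17 2-[4-(benzyloxy)-3,5-dimethoxyphenoxy]benzene-1,3,5-triol
Product: 18 2-[4-(benzyloxy)-3,5-dimethoxyphenoxy]-1,3,5-trimethoxybenzene
Conditions: Me2SO4, K2CO3, acetone, reflux, Ar
Reagents that add atoms: dimethyl sulfate, COS(=O)(=O)OC
Why: exhaustive Williamson O-methylation with a hard electrophile and a weak base, conditions that favour O- over C-methylation of phloroglucinols.

Step 11
Reactants: 18 2-[4-(benzyloxy)-3,5-dimethoxyphenoxy]-1,3,5-trimethoxybenzene
Product: 19 2,6-dimethoxy-4-(2,4,6-trimethoxyphenoxy)phenol (rings A–B phenol)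
Conditions: H2 (1 atm), Pd/C, EtOAc/MeOH, rt
Reagents that add atoms: none
Why: hydrogenolysis of the benzyl ether over palladium on carbon; methyl ethers and the diaryl ether are inert, so the ring B phenol becomes the only nucleophilic site.

Step 12
Reactants: 20 3,4,5-trimethoxyaniline
Product: 22 5-fluoro-1,2,3-trimethoxybenzene, via 3,4,5-trimethoxybenzenediazonium tetrafluoroborate 21 (not isolated)
Conditions: NOBF4, CH2Cl2, 0 °C (aniline added to the salt); then 1,2-dichlorobenzene, 110 °C
Reagents that add atoms: nitrosonium tetrafluoroborate, N#[O+].F[B-](F)(F)F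
Why: Balz–Schiemann reaction: diazotisation by the nitrosonium salt and thermal fluorodediazoniation of the aryldiazonium tetrafluoroborate.

Step 13
Reactants: 22 5-fluoro-1,2,3-trimethoxybenzene
Product: 25 6-fluoro-2,3,4-trimethoxybenzaldehyde, via 6-fluoro-2,3,4-trimethoxyphenyllithium 23 (not isolated), via lithium hemiaminal alkoxide 24 (not isolated)
Conditions: n-BuLi, THF, −78 °C; DMF, −78 °C to rt; 1 M HCl
Reagents that add atoms: N,N-dimethylformamide, CN(C)C=O
Why: directed ortho-lithiation at the only kind of ring C–H, which lies between fluorine and a methoxy group, followed by formylation with DMF; the aryllithium is kept at −78 °C to prevent loss of LiF.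

Step 14
Reactants: 19 2,6-dimethoxy-4-(2,4,6-trimethoxyphenoxy)phenol; 25 6-fluoro-2,3,4-trimethoxybenzaldehyde
Product: 26 2,3,4-trimethoxy-6-[2,6-dimethoxy-4-(2,4,6-trimethoxyphenoxy)phenoxy]benzaldehyde (rings A–C aldehyde)
Conditions: Cs2CO3, DMSO, 120 °C, Ar
Reagents that add atoms: none
Why: nucleophilic aromatic substitution (addition–elimination) of fluoride by the ring B phenoxide, the ortho formyl group stabilising the Meisenheimer adduct; no transition metal is present that could oxidise the electron-rich phenoxide.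

Step 15
Reactants: 26 rings A–C aldehyde
Product: 28 2,3,4-trimethoxy-6-[2,6-dimethoxy-4-(2,4,6-trimethoxyphenoxy)phenoxy]phenol (rings A–C phenol), via rings A–C aryl formate 27 (not isolated)
Conditions: mCPBA, CH2Cl2, 0 °C to rt; aq. Na2S2O3 wash; then K2CO3 (cat.), MeOH/THF, rt, Ar
Reagents that add atoms: 3-chloroperoxybenzoic acid (mCPBA), OOC(=O)c1cccc(Cl)c1
Why: Baeyer–Villiger oxidation of an aldehyde flanked by aryloxy and methoxy groups, where aryl migration is strongly favoured, then formate methanolysis; the activating formyl group thereby becomes the C2 oxygen of ring C.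

Step 16
Reactants: 28 rings A–C phenol; 29 4-fluoro-2,6-dimethoxybenzaldehyde
Product: 30 4-{2,3,4-trimethoxy-6-[2,6-dimethoxy-4-(2,4,6-trimethoxyphenoxy)phenoxy]phenoxy}-2,6-dimethoxybenzaldehyde (rings A–D aldehyde)
Conditions: Cs2CO3, DMSO, 90 °C, Ar
Reagents that add atoms: none
Why: SNAr para to the formyl group of 29, fluoride being displaced far faster than the ortho methoxy groups; the hindered phenoxide meets a ring carbon with two hydrogen-bearing neighbours.

Step 17
Reactants: 30 rings A–D aldehyde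
Product: 32 4-{2,3,4-trimethoxy-6-[2,6-dimethoxy-4-(2,4,6-trimethoxyphenoxy)phenoxy]phenoxy}-2,6-dimethoxyphenol (rings A–D phenol), via rings A–D aryl formate 31 (not isolated)
Conditions: mCPBA, CH2Cl2, 0 °C to rt; aq. Na2S2O3 wash; then K2CO3 (cat.), MeOH/THF, rt, Ar
Reagents that add atoms: 3-chloroperoxybenzoic acid (mCPBA), OOC(=O)c1cccc(Cl)c1
Why: Baeyer–Villiger oxidation of a 2,6-dimethoxybenzaldehyde with migration of the electron-rich aryl group, then formate methanolysis, giving the C4 hydroxyl of ring D between its two methoxy groups.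

Step 18
Reactants: 32 rings A–D phenol; 25 6-fluoro-2,3,4-trimethoxybenzaldehyde
Product: 33 rings A–E aldehyde (phenol 32 O-arylated by a 2-formyl-3,4,5-trimethoxyphenyl group)
Conditions: Cs2CO3, DMSO, 120 °C, Ar
Reagents that add atoms: none
Why: SNAr as in step 14, the ortho formyl group activating the fluoride of 25 towards the ring D phenoxide.

Step 19
Reactants: 33 rings A–E aldehyde
Product: 35 rings A–E phenol (phenol 32 O-arylated by a 2-hydroxy-3,4,5-trimethoxyphenyl group), via rings A–E aryl formate 34 (not isolated)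
Conditions: mCPBA, CH2Cl2, 0 °C to rt; aq. Na2S2O3 wash; then K2CO3 (cat.), MeOH/THF, rt, Ar
Reagents that add atoms: 3-chloroperoxybenzoic acid (mCPBA), OOC(=O)c1cccc(Cl)c1
Why: Baeyer–Villiger oxidation and formate methanolysis as in step 15, converting the formyl group into the C2 oxygen of ring E.

Step 20
Reactants: 35 rings A–E phenol; 29 4-fluoro-2,6-dimethoxybenzaldehyde
Product: 36 rings A–F aldehyde (phenol 35 O-arylated by a 4-formyl-3,5-dimethoxyphenyl group)
Conditions: Cs2CO3, DMSO, 90 °C, Ar
Reagents that add atoms: none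
Why: SNAr para to the formyl group as in step 16.

Step 21
Reactants: 36 rings A–F aldehyde
Product: 38 rings A–F phenol (phenol 35 O-arylated by a 4-hydroxy-3,5-dimethoxyphenyl group), via rings A–F aryl formate 37 (not isolated)
Conditions: mCPBA, CH2Cl2, 0 °C to rt; aq. Na2S2O3 wash; then K2CO3 (cat.), MeOH/THF, rt, Ar
Reagents that add atoms: 3-chloroperoxybenzoic acid (mCPBA), OOC(=O)c1cccc(Cl)c1
Why: Baeyer–Villiger oxidation and formate methanolysis as in step 17, giving the C4 hydroxyl of ring F.

Step 22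
Reactants: 38 rings A–F phenol; 29 4-fluoro-2,6-dimethoxybenzaldehyde
Product: 39 rings A–G aldehyde (phenol 38 O-arylated by a 4-formyl-3,5-dimethoxyphenyl group)
Conditions: Cs2CO3, DMSO, 90 °C, Ar
Reagents that add atoms: none
Why: SNAr para to the formyl group as in step 16; the same building block serves for ring G because its formyl carbon becomes the C4 oxygen of ring G.

Step 23
Reactants: 39 rings A–G aldehyde
Product: 41 rings A–G phenol (heptadeca-O-methyl ether of the target; C4 hydroxyl of ring G free), via rings A–G aryl formate 40 (not isolated)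
Conditions: mCPBA, CH2Cl2, 0 °C to rt; aq. Na2S2O3 wash; then K2CO3 (cat.), MeOH/THF, rt, Ar
Reagents that add atoms: 3-chloroperoxybenzoic acid (mCPBA), OOC(=O)c1cccc(Cl)c1
Why: Baeyer–Villiger oxidation and formate methanolysis as in step 17, completing the oxygen pattern of ring G.

Step 24
Reactants: 41 rings A–G phenol
Product: 42 CNP0292517.0 (target)
Conditions: BBr3 (excess), CH2Cl2, −78 °C to rt, Ar; H2O, 0 °C; chromatography on a dextran gel or reversed phase under Ar
Reagents that add atoms: none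
Why: BBr3 cleaves aryl methyl ethers by bromide attack at the methyl carbon of the boron-coordinated ether, whereas the six diaryl ethers, which have no sp3 carbon on oxygen, survive; the aqueous quench hydrolyses the aryl borates.

**Compound list**

1 | syringaldehyde | COc1cc(C=O)cc(OC)c1O | starting material
2 | 4-(benzyloxy)-3,5-dimethoxybenzaldehyde | COc1cc(C=O)cc(OC)c1OCc1ccccc1 | intermediate
3 | 4-(benzyloxy)-3,5-dimethoxyphenyl formate (not isolated) | COc1cc(OC=O)cc(OC)c1OCc1ccccc1 | intermediate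
4 | 4-(benzyloxy)-3,5-dimethoxyphenol | COc1cc(O)cc(OC)c1OCc1ccccc1 | intermediate
5 | dimethyl chloromalonate | COC(=O)C(Cl)C(=O)OC | starting material
6 | dimethyl 2-[4-(benzyloxy)-3,5-dimethoxyphenoxy]propanedioate | COC(=O)C(Oc1cc(OC)c(OCc2ccccc2)c(OC)c1)C(=O)OC | intermediate
7 | 2-[4-(benzyloxy)-3,5-dimethoxyphenoxy]-3-methoxy-3-oxopropanoic acid (racemic) | COC(=O)C(Oc1cc(OC)c(OCc2ccccc2)c(OC)c1)C(O)=O | intermediate
8 | methyl acetoacetate | COC(=O)CC(C)=O | starting material
9 | methyl 3-(trimethylsilyloxy)but-2-enoate (E/Z mixture) | COC(=O)C=C(C)O[Si](C)(C)C | intermediate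
10 | lithium ester dienolate of 9 (not isolated) | COC(O[Li])=CC(=C)O[Si](C)(C)C | intermediate
11 | 1-methoxy-1,3-bis(trimethylsilyloxy)buta-1,3-diene | COC(O[Si](C)(C)C)=CC(=C)O[Si](C)(C)C | intermediate
12 | methyl 2-[4-(benzyloxy)-3,5-dimethoxyphenoxy]-3-chloro-3-oxopropanoate (racemic, not isolated) | COC(=O)C(Oc1cc(OC)c(OCc2ccccc2)c(OC)c1)C(Cl)=O | intermediate
13 | dimethyl 2-[4-(benzyloxy)-3,5-dimethoxyphenoxy]-3-oxo-5-(trimethylsilyloxy)hept-5-enedioate (racemic, not isolated) | COC(=O)C(Oc1cc(OC)c(OCc2ccccc2)c(OC)c1)C(=O)CC(O[Si](C)(C)C)=CC(=O)OC | intermediate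
14 | dimethyl 2-[4-(benzyloxy)-3,5-dimethoxyphenoxy]-3,5-dioxoheptanedioate (racemic; key-step precursor) | COC(=O)C(Oc1cc(OC)c(OCc2ccccc2)c(OC)c1)C(=O)CC(=O)CC(=O)OC | intermediate
15 | methyl 3-[4-(benzyloxy)-3,5-dimethoxyphenoxy]-2,4,6-trihydroxybenzoate (key-step product) | COC(=O)c1c(O)cc(O)c(Oc2cc(OC)c(OCc3ccccc3)c(OC)c2)c1O | intermediate
16 | 3-[4-(benzyloxy)-3,5-dimethoxyphenoxy]-2,4,6-trihydroxybenzoic acid (not isolated) | OC(=O)c1c(O)cc(O)c(Oc2cc(OC)c(OCc3ccccc3)c(OC)c2)c1O | intermediate
17 | 2-[4-(benzyloxy)-3,5-dimethoxyphenoxy]benzene-1,3,5-triol | Oc1cc(O)c(Oc2cc(OC)c(OCc3ccccc3)c(OC)c2)c(O)c1 | intermediate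
18 | 2-[4-(benzyloxy)-3,5-dimethoxyphenoxy]-1,3,5-trimethoxybenzene | COc1cc(OC)c(Oc2cc(OC)c(OCc3ccccc3)c(OC)c2)c(OC)c1 | intermediate
19 | 2,6-dimethoxy-4-(2,4,6-trimethoxyphenoxy)phenol (rings A–B phenol) | COc1cc(OC)c(Oc2cc(OC)c(O)c(OC)c2)c(OC)c1 | intermediate
20 | 3,4,5-trimethoxyaniline | COc1cc(N)cc(OC)c1OC | starting material
21 | 3,4,5-trimethoxybenzenediazonium tetrafluoroborate (not isolated) | COc1cc([N+]#N)cc(OC)c1OC.F[B-](F)(F)F | intermediate
22 | 5-fluoro-1,2,3-trimethoxybenzene | COc1cc(F)cc(OC)c1OC | intermediate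
23 | 6-fluoro-2,3,4-trimethoxyphenyllithium (not isolated) | [Li]c1c(F)cc(OC)c(OC)c1OC | intermediate
24 | lithium (dimethylamino)(6-fluoro-2,3,4-trimethoxyphenyl)methanolate (racemic, not isolated) | CN(C)C(O[Li])c1c(F)cc(OC)c(OC)c1OC | intermediate
25 | 6-fluoro-2,3,4-trimethoxybenzaldehyde | O=Cc1c(F)cc(OC)c(OC)c1OC | intermediate
26 | rings A–C aldehyde, 2,3,4-trimethoxy-6-[2,6-dimethoxy-4-(2,4,6-trimethoxyphenoxy)phenoxy]benzaldehyde | COc1cc(OC)c(Oc2cc(OC)c(Oc3cc(OC)c(OC)c(OC)c3C=O)c(OC)c2)c(OC)c1 | intermediate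
27 | rings A–C aryl formate (formate ester of 28, not isolated) | COc1cc(OC)c(Oc2cc(OC)c(Oc3cc(OC)c(OC)c(OC)c3OC=O)c(OC)c2)c(OC)c1 | intermediate
28 | rings A–C phenol, 2,3,4-trimethoxy-6-[2,6-dimethoxy-4-(2,4,6-trimethoxyphenoxy)phenoxy]phenol | COc1cc(OC)c(Oc2cc(OC)c(Oc3cc(OC)c(OC)c(OC)c3O)c(OC)c2)c(OC)c1 | intermediate
29 | 4-fluoro-2,6-dimethoxybenzaldehyde | COc1cc(F)cc(OC)c1C=O | starting material
30 | rings A–D aldehyde (28 O-arylated by a 4-formyl-3,5-dimethoxyphenyl group) | COc1cc(OC)c(Oc2cc(OC)c(Oc3cc(OC)c(OC)c(OC)c3Oc3cc(OC)c(C=O)c(OC)c3)c(OC)c2)c(OC)c1 | intermediate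
31 | rings A–D aryl formate (formate ester of 32, not isolated) | COc1cc(OC)c(Oc2cc(OC)c(Oc3cc(OC)c(OC)c(OC)c3Oc3cc(OC)c(OC=O)c(OC)c3)c(OC)c2)c(OC)c1 | intermediate
32 | rings A–D phenol (28 O-arylated by a 4-hydroxy-3,5-dimethoxyphenyl group) | COc1cc(OC)c(Oc2cc(OC)c(Oc3cc(OC)c(OC)c(OC)c3Oc3cc(OC)c(O)c(OC)c3)c(OC)c2)c(OC)c1 | intermediate
33 | rings A–E aldehyde (32 O-arylated by a 2-formyl-3,4,5-trimethoxyphenyl group) | COc1cc(OC)c(Oc2cc(OC)c(Oc3cc(OC)c(OC)c(OC)c3Oc3cc(OC)c(Oc4cc(OC)c(OC)c(OC)c4C=O)c(OC)c3)c(OC)c2)c(OC)c1 | intermediate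
34 | rings A–E aryl formate (formate ester of 35, not isolated) | COc1cc(OC)c(Oc2cc(OC)c(Oc3cc(OC)c(OC)c(OC)c3Oc3cc(OC)c(Oc4cc(OC)c(OC)c(OC)c4OC=O)c(OC)c3)c(OC)c2)c(OC)c1 | intermediate
35 | rings A–E phenol (32 O-arylated by a 2-hydroxy-3,4,5-trimethoxyphenyl group) | COc1cc(OC)c(Oc2cc(OC)c(Oc3cc(OC)c(OC)c(OC)c3Oc3cc(OC)c(Oc4cc(OC)c(OC)c(OC)c4O)c(OC)c3)c(OC)c2)c(OC)c1 | intermediate
36 | rings A–F aldehyde (35 O-arylated by a 4-formyl-3,5-dimethoxyphenyl group) | COc1cc(OC)c(Oc2cc(OC)c(Oc3cc(OC)c(OC)c(OC)c3Oc3cc(OC)c(Oc4cc(OC)c(OC)c(OC)c4Oc4cc(OC)c(C=O)c(OC)c4)c(OC)c3)c(OC)c2)c(OC)c1 | intermediate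
37 | rings A–F aryl formate (formate ester of 38, not isolated) | COc1cc(OC)c(Oc2cc(OC)c(Oc3cc(OC)c(OC)c(OC)c3Oc3cc(OC)c(Oc4cc(OC)c(OC)c(OC)c4Oc4cc(OC)c(OC=O)c(OC)c4)c(OC)c3)c(OC)c2)c(OC)c1 | intermediate
38 | rings A–F phenol (35 O-arylated by a 4-hydroxy-3,5-dimethoxyphenyl group) | COc1cc(OC)c(Oc2cc(OC)c(Oc3cc(OC)c(OC)c(OC)c3Oc3cc(OC)c(Oc4cc(OC)c(OC)c(OC)c4Oc4cc(OC)c(O)c(OC)c4)c(OC)c3)c(OC)c2)c(OC)c1 | intermediate
39 | rings A–G aldehyde (38 O-arylated by a 4-formyl-3,5-dimethoxyphenyl group) | COc1cc(OC)c(Oc2cc(OC)c(Oc3cc(OC)c(OC)c(OC)c3Oc3cc(OC)c(Oc4cc(OC)c(OC)c(OC)c4Oc4cc(OC)c(Oc5cc(OC)c(C=O)c(OC)c5)c(OC)c4)c(OC)c3)c(OC)c2)c(OC)c1 | intermediate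
40 | rings A–G aryl formate (formate ester of 41, not isolated) | COc1cc(OC)c(Oc2cc(OC)c(Oc3cc(OC)c(OC)c(OC)c3Oc3cc(OC)c(Oc4cc(OC)c(OC)c(OC)c4Oc4cc(OC)c(Oc5cc(OC)c(OC=O)c(OC)c5)c(OC)c4)c(OC)c3)c(OC)c2)c(OC)c1 | intermediate
41 | rings A–G phenol (heptadeca-O-methyl ether of the target, C4 hydroxyl of ring G free) | COc1cc(OC)c(Oc2cc(OC)c(Oc3cc(OC)c(OC)c(OC)c3Oc3cc(OC)c(Oc4cc(OC)c(OC)c(OC)c4Oc4cc(OC)c(Oc5cc(OC)c(O)c(OC)c5)c(OC)c4)c(OC)c3)c(OC)c2)c(OC)c1 | intermediate
42 | CNP0292517.0 | Oc1cc(O)c(Oc2cc(O)c(Oc3cc(O)c(O)c(O)c3Oc3cc(O)c(Oc4cc(O)c(O)c(O)c4Oc4cc(O)c(Oc5cc(O)c(O)c(O)c5)c(O)c4)c(O)c3)c(O)c2)c(O)c1 | target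

**Step count**

Total: 24 steps. Longest linear sequence: 20 steps (steps 1–4, 7–11 and 14–24); steps 5–6 and 12–13 are side branches.

**Steps most likely to fail**

Step 8. The polyenolate of 14 may be diverted into 2-pyranone formation, closure from C2 onto C7, or retro-Claisen fragmentation of the 1,3-diketone faster than it closes from C6 onto C1. The fallback keeps the same ring closure but runs it on a chain with one more ester, the classical acetonedicarboxylate–malonate type of phloroglucinol synthesis. It sets out from acid 7, which is converted to acid chloride 12 as in step 7 and used to C-acylate the magnesium enolate of commercial dimethyl 3-oxopentanedioate (MgCl2, Et3N, MeCN, 0 °C). This should give trimethyl 1-[4-(benzyloxy)-3,5-dimethoxyphenoxy]-2,4-dioxopentane-1,3,5-tricarboxylate F1, whose central carbon sits as a stable tricarbonyl enolate and so resists fragmentation. NaOMe in MeOH should then close ring A in the same Dieckmann mode to dimethyl 5-[4-(benzyloxy)-3,5-dimethoxyphenoxy]-2,4,6-trihydroxybenzene-1,3-dicarboxylate F2. Saponification with degassed aqueous NaOH gives 5-[4-(benzyloxy)-3,5-dimethoxyphenoxy]-2,4,6-trihydroxybenzene-1,3-dicarboxylic acid F3 (not isolated), which should lose both carboxyl groups on acidification and warming. The route is rejoined at triol 17.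

Step 14 (and its repeat, step 18). Addition of the hindered 2,6-dimethoxyphenoxide to 25 is slowed by the methoxy group para to fluorine, so oxidation of the phenoxide or substitution of the methoxy group ortho to the formyl group may compete. The fallback replaces SNAr by a copper-catalysed Ullmann ether synthesis. Commercial 5-bromo-1,2,3-trimethoxybenzene is formylated at its only free ring position (Rieche formylation, Cl2CHOMe, TiCl4, CH2Cl2, 0 °C) to 6-bromo-2,3,4-trimethoxybenzaldehyde F4. This is coupled with phenol 19 (CuI, picolinic acid, K3PO4, DMSO, 90 °C, Ar), the ortho formyl group assisting the reaction at copper. The product is aldehyde 26, and the route continues with step 15; the same change would serve step 18 (32 with F4 to give 33).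

Step 24. Seventeen ether cleavages may not all go to completion, and the octadecaphenol may be oxidised by air during isolation. The fallback isolates the product as a stable derivative. Starting from 41, the crude product of the BBr3 reaction is not purified but acetylated at once (Ac2O, pyridine, DMAP cat., rt) to the octadecaacetate of 42, F5. F5 can be chromatographed on silica and separated from partially methylated material, which is returned to the BBr3 treatment. Acid-catalysed methanolysis (HCl in degassed MeOH, 40 °C, Ar) should then release target 42.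

**Further compounds**

F1 | step 8 | trimethyl 1-[4-(benzyloxy)-3,5-dimethoxyphenoxy]-2,4-dioxopentane-1,3,5-tricarboxylate (mixture of stereoisomers and tautomers) | COC(=O)C(Oc1cc(OC)c(OCc2ccccc2)c(OC)c1)C(=O)C(C(=O)OC)C(=O)CC(=O)OC
F2 | step 8 | dimethyl 5-[4-(benzyloxy)-3,5-dimethoxyphenoxy]-2,4,6-trihydroxybenzene-1,3-dicarboxylate | COC(=O)c1c(O)c(Oc2cc(OC)c(OCc3ccccc3)c(OC)c2)c(O)c(C(=O)OC)c1O
F3 | step 8 | 5-[4-(benzyloxy)-3,5-dimethoxyphenoxy]-2,4,6-trihydroxybenzene-1,3-dicarboxylic acid | OC(=O)c1c(O)c(Oc2cc(OC)c(OCc3ccccc3)c(OC)c2)c(O)c(C(O)=O)c1O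
F4 | step 14 | 6-bromo-2,3,4-trimethoxybenzaldehyde | O=Cc1c(Br)cc(OC)c(OC)c1OC
F5 | step 24 | octadecaacetate of 42 | CC(=O)Oc1cc(OC(C)=O)c(Oc2cc(OC(C)=O)c(Oc3cc(OC(C)=O)c(OC(C)=O)c(OC(C)=O)c3Oc3cc(OC(C)=O)c(Oc4cc(OC(C)=O)c(OC(C)=O)c(OC(C)=O)c4Oc4cc(OC(C)=O)c(Oc5cc(OC(C)=O)c(OC(C)=O)c(OC(C)=O)c5)c(OC(C)=O)c4)c(OC(C)=O)c3)c(OC(C)=O)c2)c(OC(C)=O)c1
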